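**Assumption:** irigenin has no stereocentre (the SMILES carries no stereodescriptors and the molecule is achiral), so the "single enantiomer" is simply the compound itself and no stereocontrol is required.

## Retrosynthetic overview

1. Irigenin ⇐ tri-MOM-protected isoflavone by a final acid deprotection of the 5-, 7- and 3'-OH groups.
2. C3–C1' bond ⇐ Suzuki–Miyaura coupling of a 3-iodochromone (A/C fragment, 22 heavy atoms) with an arylboronic acid (B fragment, 17 heavy atoms).
3. Iodochromone ⇐ enaminone iodocyclisation ⇐ o-hydroxyacetophenone ⇐ symmetric 4-methoxy-3,5-bis(MOM-oxy)phenol ⇐ resorcinol (directed ortho-metalation/hydroxylation, then Ir C–H borylation/oxidation). The symmetry of this phenol removes the 6-OMe versus 8-OMe ambiguity.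
4. Boronic acid ⇐ Ir C–H borylation of MOM-protected 2,3-dimethoxyphenol ⇐ veratrole ⇐ catechol.
5. Ring order: both benzene rings come from the starting materials (resorcinol → A, catechol → B). The only ring built is the pyran-4-one C ring (step 8), before the fragment coupling.

## Fragment A/C (from resorcinol)

**Step 1**
Reactants: 1, resorcinol (benzene-1,3-diol)
Product: 2, 1,3-bis(methoxymethoxy)benzene
Conditions: MOMCl (2.5 equiv), i-Pr2NEt, CH2Cl2, 0 °C → rt
Reagents that add atoms: chloromethyl methyl ether (MOMCl), COCCl
Why: Williamson-type O-alkylation protects both phenols as MOM acetals, which also act as ortho-directing groups in step 2.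

**Step 2**
Reactants: 2, 1,3-bis(methoxymethoxy)benzene
Product: 3, 2,6-bis(methoxymethoxy)phenol
Conditions: n-BuLi, THF, 0 °C → rt; B(OMe)3, −78 °C → rt; then 30% H2O2, aq. NaOH, 0 °C
Reagents that add atoms: hydrogen peroxide, OO (the oxygen; boron is only transient)
Why: Directed ortho-metalation occurs at C2, which is flanked by two OMOM groups; borate trapping and boronate oxidation (1,2-aryl shift to oxygen) give the phenol.

**Step 3**
Reactants: 3, 2,6-bis(methoxymethoxy)phenol
Product: 4, 2-methoxy-1,3-bis(methoxymethoxy)benzene
Conditions: MeI, K2CO3, DMF, rt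
Reagents that add atoms: iodomethane, CI
Why: Williamson O-methylation of the only free phenol installs the future 6-OMe.

**Step 4**
Reactants: 4, 2-methoxy-1,3-bis(methoxymethoxy)benzene
Product: 5, 4-methoxy-3,5-bis(methoxymethoxy)phenol
Conditions: [Ir(OMe)(cod)]2 (2 mol %), dtbpy (4 mol %), B2pin2, THF, 80 °C; then aq. NaOH, 30% H2O2, 0 °C (one pot)
Reagents that add atoms: hydrogen peroxide, OO (the oxygen; B2pin2 supplies boron only transiently)
Why: Sterically controlled Ir-catalysed C–H borylation (Hartwig–Miyaura) goes to C5, the only C–H with no ortho substituent, and in-situ boronate oxidation gives a C2-symmetric phenol.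

**Step 5**
Reactants: 5, 4-methoxy-3,5-bis(methoxymethoxy)phenol
Product: 6, 2-iodo-4-methoxy-3,5-bis(methoxymethoxy)phenol
Conditions: NIS (1.0 equiv), DMF, −20 → 0 °C, dark
Reagents that add atoms: N-iodosuccinimide, O=C1CCC(=O)N1I
Why: Electrophilic aromatic iodination ortho to the phenol; the two open positions are equivalent, so one equivalent of NIS gives a single mono-iodide under non-acidic, MOM-safe conditions.

**Step 6**
Reactants: 6, 2-iodo-4-methoxy-3,5-bis(methoxymethoxy)phenol
Product: 7, 1-[6-hydroxy-3-methoxy-2,4-bis(methoxymethoxy)phenyl]ethan-1-one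
Conditions: NaH (1.1 equiv), THF, 0 °C; t-BuLi (2.1 equiv), −78 °C; MeC(O)N(OMe)Me, −78 → 0 °C; aq. NH4Cl
Reagents that add atoms: N-methoxy-N-methylacetamide, CC(=O)N(C)OC
Why: Iodine–lithium exchange on the sodium phenoxide gives the o-lithiophenoxide, and Weinreb amide acylation (stable chelated tetrahedral intermediate, no over-addition) installs the acetyl group without Lewis acid, so the MOM groups survive.

**Step 7**
Reactants: 7, 1-[6-hydroxy-3-methoxy-2,4-bis(methoxymethoxy)phenyl]ethan-1-one
Product: 8, (E)-3-(dimethylamino)-1-[6-hydroxy-3-methoxy-2,4-bis(methoxymethoxy)phenyl]prop-2-en-1-one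
Conditions: DMF-DMA (3 equiv), toluene, 90 °C
Reagents that add atoms: N,N-dimethylformamide dimethyl acetal, COC(OC)N(C)C
Why: Condensation of the methyl ketone with the formamide acetal gives the vinylogous amide (enaminone); the chelated phenol is left untouched.

**Step 8**
Reactants: 8, the enaminone from step 7
Product: 9, 3-iodo-6-methoxy-5,7-bis(methoxymethoxy)-4H-chromen-4-one
Conditions: I2 (1.5 equiv), pyridine, CHCl3, rt; Na2S2O3 work-up
Reagents that add atoms: iodine, II
Why: Gammill iodocyclisation: α-iodination of the enaminone, 6-endo attack by the only free phenol and loss of Me2NH close the pyranone; the amine/pyridine buffer keeps the MOM groups intact.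

## Fragment B (from catechol)

**Step 9**
Reactants: 10, catechol (benzene-1,2-diol)
Product: 11, 1,2-dimethoxybenzene (veratrole)
Conditions: MeI (2.5 equiv), K2CO3, acetone, reflux
Reagents that add atoms: iodomethane, CI
Why: Double Williamson O-methylation.

**Step 10**
Reactants: 11, 1,2-dimethoxybenzene
Product: 12, 2,3-dimethoxyphenol
Conditions: n-BuLi, TMEDA, Et2O, 0 °C → rt; B(OMe)3, −78 °C → rt; then 30% H2O2, aq. NaOH, 0 °C
Reagents that add atoms: hydrogen peroxide, OO
Why: Directed ortho-metalation next to OMe (C3), then borate trapping and boronate oxidation, gives the 1,2,3-trioxygenated ring with one differentiated oxygen.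

**Step 11**
Reactants: 12, 2,3-dimethoxyphenol
Product: 13, 1,2-dimethoxy-3-(methoxymethoxy)benzene
Conditions: MOMCl, i-Pr2NEt, CH2Cl2, 0 °C → rt
Reagents that add atoms: chloromethyl methyl ether, COCCl
Why: MOM protection of the future 3'-OH; MOM has no aryl C–H that could compete in the borylation and is removed together with the A-ring MOM groups.

**Step 12**
Reactants: 13, 1,2-dimethoxy-3-(methoxymethoxy)benzene
Product: 14, 2-[3,4-dimethoxy-5-(methoxymethoxy)phenyl]-4,4,5,5-tetramethyl-1,3,2-dioxaborolane
Conditions: [Ir(OMe)(cod)]2 (2 mol %), dtbpy (4 mol %), B2pin2, THF, 80 °C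
Reagents that add atoms: bis(pinacolato)diboron, CC1(C)OB(OC1(C)C)B1OC(C)(C)C(C)(C)O1
Why: Ir-catalysed C–H borylation is sterically directed to C5, the only C–H not ortho to a substituent; electrophilic halogenation cannot reach this position.

**Step 13**
Reactants: 14, the pinacol boronate from step 12
Product: 15, [3,4-dimethoxy-5-(methoxymethoxy)phenyl]boronic acid
Conditions: NaIO4, NH4OAc, acetone/H2O, rt
Reagents that add atoms: water, O
Why: Oxidative cleavage of the released pinacol drives boronate hydrolysis at neutral pH (MOM-safe); the free boronic acid is purified by extraction and transmetalates quickly under the mild carbonate base that the iodochromone tolerates.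

## Fragment coupling and end game

**Step 14**
Reactants: 9, 3-iodo-6-methoxy-5,7-bis(methoxymethoxy)-4H-chromen-4-one; 15, [3,4-dimethoxy-5-(methoxymethoxy)phenyl]boronic acid (1.3 equiv)
Product: 16, 3-[3,4-dimethoxy-5-(methoxymethoxy)phenyl]-6-methoxy-5,7-bis(methoxymethoxy)-4H-chromen-4-one
Conditions: Pd(dppf)Cl2·CH2Cl2 (5 mol %), 2 M aq. Na2CO3, DME, 80 °C, degassed
Reagents that add atoms: none
Why: Suzuki–Miyaura cross-coupling of the vinylogous-ester C3–I bond (fast oxidative addition) with an unhindered arylboronic acid forms the isoflavone C3–C1' bond; the MOM acetals are base-stable.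

**Step 15**
Reactants: 16, the tri-MOM isoflavone from step 14
Product: 17, irigenin (5,7-dihydroxy-3-(3-hydroxy-4,5-dimethoxyphenyl)-6-methoxy-4H-chromen-4-one)
Conditions: 3 M aq. HCl, MeOH/THF, 60 °C
Reagents that add atoms: none
Why: Acid-catalysed acetal hydrolysis removes all three MOM groups while the aryl methyl ethers and the chromone are stable; no stereocentre is involved.

## Compound list

1 | resorcinol | Oc1cccc(O)c1 | starting material
2 | 1,3-bis(methoxymethoxy)benzene | COCOc1cccc(OCOC)c1 | intermediate
3 | 2,6-bis(methoxymethoxy)phenol | COCOc1cccc(OCOC)c1O | intermediate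
4 | 2-methoxy-1,3-bis(methoxymethoxy)benzene | COCOc1cccc(OCOC)c1OC | intermediate
5 | 4-methoxy-3,5-bis(methoxymethoxy)phenol | COCOc1cc(O)cc(OCOC)c1OC | intermediate
6 | 2-iodo-4-methoxy-3,5-bis(methoxymethoxy)phenol | COCOc1cc(O)c(I)c(OCOC)c1OC | intermediate
7 | 1-[6-hydroxy-3-methoxy-2,4-bis(methoxymethoxy)phenyl]ethan-1-one | CC(=O)c1c(O)cc(OCOC)c(OC)c1OCOC | intermediate
8 | (E)-3-(dimethylamino)-1-[6-hydroxy-3-methoxy-2,4-bis(methoxymethoxy)phenyl]prop-2-en-1-one | CN(C)/C=C/C(=O)c1c(O)cc(OCOC)c(OC)c1OCOC | intermediate
9 | 3-iodo-6-methoxy-5,7-bis(methoxymethoxy)-4H-chromen-4-one | COCOc1cc2occ(I)c(=O)c2c(OCOC)c1OC | intermediate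
10 | catechol | Oc1ccccc1O | starting material
11 | 1,2-dimethoxybenzene (veratrole) | COc1ccccc1OC | intermediate
12 | 2,3-dimethoxyphenol | COc1cccc(O)c1OC | intermediate
13 | 1,2-dimethoxy-3-(methoxymethoxy)benzene | COCOc1cccc(OC)c1OC | intermediate
14 | 2-[3,4-dimethoxy-5-(methoxymethoxy)phenyl]-4,4,5,5-tetramethyl-1,3,2-dioxaborolane | COCOc1cc(B2OC(C)(C)C(C)(C)O2)cc(OC)c1OC | intermediate
15 | [3,4-dimethoxy-5-(methoxymethoxy)phenyl]boronic acid | COCOc1cc(B(O)O)cc(OC)c1OC | intermediate
16 | 3-[3,4-dimethoxy-5-(methoxymethoxy)phenyl]-6-methoxy-5,7-bis(methoxymethoxy)-4H-chromen-4-one | COCOc1cc(-c2coc3cc(OCOC)c(OC)c(OCOC)c3c2=O)cc(OC)c1OC | intermediate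
17 | irigenin | COc1cc(-c2coc3cc(O)c(OC)c(O)c3c2=O)cc(O)c1OC | target

## Summary

**Total step count:** 15.
**Longest linear sequence:** 10 (steps 1–8, 14, 15), which is two thirds of the total; the B branch is 5 steps (9–13).

**Steps most likely to fail, with fallbacks**

1. **Step 4, Ir C–H borylation/oxidation of the electron-rich bis-MOM arene** (slow turnover, or over-oxidation of the very electron-rich phenol). Fallback: reach phenol 5 by carbonyl-to-phenol chemistry from 4-bromophenol (8 heavy atoms). The sequence is Duff double ortho-formylation, O-methylation, Dakin/Baeyer–Villiger oxidation and hydrolysis to 5-bromo-2-methoxyresorcinol, bis-MOM protection, then Br/Li exchange–borate–H2O2 to install the phenol.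
2. **Step 6, o-lithiophenoxide generation and Weinreb acylation** (protonation of the dianion, enolisation of the amide). Fallback: avoid the aryl-lithium altogether by ortho-formylating phenol 5 directly (MgCl2, Et3N, paraformaldehyde), then MeMgBr addition and MnO2 oxidation to give ketone 7.
3. **Step 14, Suzuki coupling of the hindered, base-sensitive 5-OMOM-3-iodochromone** (protodeiodination, pyranone ring opening). Fallback: switch to a deoxybenzoin construction. Convert boronate 14 to the arylacetic Weinreb amide (Pd coupling with 2-bromo-N-methoxy-N-methylacetamide), acylate the dianion of iodophenol 6 with it, close the pyranone with DMF-DMA, then remove the MOM groups.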